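(The earlier runs and the new flask come from a simulation for substances that don't exist, noise included.)

The easy mistake is to read Monday's free base, 80.0% of the electrophile charged, as a ceiling on reaction. The midnight run had 93.0%, yet it had used 99.1% of its electrophile by 5.00 d.

| flask | electrophile | nucleophile | free base | protic impurity | remark | time |
|---|---|---|---|---|---|---|
| midnight | 0.10 M | 0.10 M | 0.093 M | 0.050 M | run made earlier |  |
| winter | 0.10 M | 0.10 M | 0.19 M | 0.050 M | run made earlier |  |
| Monday's | 0.10 M | 0.100 M | 0.0800 M | 0.0500 M |  | 10 d |
| Thursday's | 0.10 M | 0.100 M | 0.160 M | 0.0500 M |  | 10 d |

- midnight (time / d: electrophile / %, target / %): 1.04: 12.8, 77.2; 2.08: 5.5, 82.9; 3.00: 3.1, 84.5; 4.00: 1.9, 85.3; 5.00: 0.9, 86.5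
- winter (time / d: electrophile / %, target / %): 0.417: 29.2, 65.0; 0.833: 14.8, 76.3; 1.25: 8.9, 81.5; 2.50: 2.9, 86.1; 5.00: 0.5, 87.7

(standard deviation of a reading: 0.3 percentage points)

- part of the electrophile that has reacted at the end, Monday's
- part of the electrophile that has reacted at the end, Thursday's
- what raising the concentration of free base from its lowest to its highest value here does to the part of the electrophile that has reacted (changes below 5 percentage points count as none) (it rises / it falls / no change)



My bench rule is that a tail keeps halving at a steady pace. Between 3.00 d and 5.00 d the midnight readings give a half-life near 1.12 d, though the scatter weighs heavily on readings this small, and the winter run gives 0.986 d. Monday's holds less base than midnight, so I also try a tail twice as slow. Running on from the last readings, I expect 0.0409% to 0.192% of the electrophile left on Monday's and 0.0149% on Thursday's. That gap of 0.18 percentage points is under the 5 points margin, so I expect no change.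

The rule needs partners to last. At midnight's last reading, 12.6% of the charge is neither electrophile nor target, and I assign that to the protic impurity, whose charge is half the electrophile's. So I watch the cover: 1.50 on both new flasks, nucleophile plus protic impurity charged over electrophile charged. If each electrophile takes one partner, I put the rule's border at a cover of 1; below it, I expect the reacted share to stop near the cover.

The forecast, under my figure for Monday's, gives 98.7% for Monday's, 99.9% for Thursday's and no change, since “Thursday's goes essentially to completion”. The flask gives 99.9% on Monday's and >99.9% on Thursday's, a change of 0.13 points, which reads as no change.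

    electrophile + nucleophile → acid set free + target (k = 2.10 L mol⁻¹ h⁻¹)
    nucleophile + acid set free ⇌ protonated nucleophile, settled at all times (K = 53000 L mol⁻¹)
    acid set free + free base ⇌ salt of the base, settled at all times (K = 3.70 × 10⁵ L mol⁻¹)
    crystals ⇌ acid set free, rate k4*(cs4 - [acid set free]) while solid is left; crystals form when [acid set free] > cs4 (solubility = 0.0700 M, k = 0.500 h⁻¹)
    electrophile + acid set free → side product (k = 0.150 L mol⁻¹ h⁻¹)
    electrophile + protic impurity → quenched substrate (k = 0.250 L mol⁻¹ h⁻¹)

At a cover of 1.50, electrophile is the limiting reagent on Thursday's: 0.0095% of it stands at the end beside 76% of the protic impurity, and its half-life by the step to target, 1.3 d at that time, is short against the 10 d. A flask like Thursday's but charged with 0.40 M of electrophile has a cover of 0.375, and there 37.5% has reacted, with 0% of the nucleophile, 0% of the protic impurity and 62% of the electrophile left.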